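## The problem

The target is a 22-carbon acid with a single ring, a 1,2-dioxane. Numbering the chain from the carboxyl carbon C1, the ring is C3–C4–C5–C6 plus two oxygens, called O3 (on C3) and O6 (on C6) here. C3 carries the CH2CO2H arm, and C6 is a peroxyketal carbon bearing OCH3 and the chain C7–C22 with a C10≡C11 triple bond conjugated to an E C12=C13 double bond. A synthesis has to join two carbons in a 1,4-relationship through an O–O unit, and after that nothing reducing, strongly basic or hot may meet the peroxide. There are two stereocentres, C3 (S) and C6 (R). C6 is exchangeable: in acidic methanol a 6-methoxy-1,2-dioxane equilibrates through a peroxycarbenium ion and settles with OCH3 axial and both carbon substituents equatorial, which is the cis relation of OCH3 and CH2CO2H in the target. C3 therefore controls C6, nothing in the molecule controls C3, and the real stereochemical task is the absolute configuration of one secondary peroxide carbon. The fragile groups are: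
- the O–O bond, which is attacked by phosphines, low-valent metals and hydrides, and can open under base by Kornblum–DeLaMare cleavage at C3–H or by retro-conjugate elimination, since O3 is β to the C1 carbonyl;
- the acid-labile peroxyketal;
- the enyne, which should not see peracid or oxygen radicals and is best attached last.

The feature that opens the route is that C6 carries an oxygen substituent where a bond to C1 could stand. With C1 bonded to C6 as a ketone, C1–C6 form a cyclohexenone, the dioxane becomes the peroxide bridge of a 2,3-dioxabicyclo[2.2.2]octan-5-one, and this bicycle is the formal adduct of O2 across C6 and C3 of a cross-conjugated cyclohexadienolate. A Baeyer–Villiger insertion beside C6 later exchanges C6–C1 for C6–O and returns C1 as the acid.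

## Retrosynthesis

**C11–C12.** Target 19 is cut at the sp–sp2 bond into the terminal alkyne 15 and (E)-1-iodoundec-1-ene 18, which comes from undec-1-yne 16 through the alkenylzirconocene 17. Carrying the whole chain from the start would expose the alkene to O2, peracid and acid, and an olefination would have to set the E geometry beside a peroxide. This cut removes eleven carbons and the only alkene geometry from the main line. The forward coupling must run at room temperature beside a dialkyl peroxide and a free acid.

**Alkyne cap.** 15 goes back to its C-silylated form 14. A terminal alkyne C–H would not survive the amide-base steps. Triisopropylsilyl is chosen over trimethylsilyl because the key step uses fluoride catalytically at low temperature. The cap must later leave with fluoride without base damage to the β-peroxy acid.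

**C6–OCH3.** In 14 the C6–OCH3 bond is cut and the C1 carboxyl oxygen is bonded to C6 instead, giving the bridged lactone 13, a 2,6,7-trioxabicyclo[3.2.2]nonan-3-one. Compared with ketalising a separate hydroperoxy ketone, the acyloxy peroxyketal already holds C6 at the ketal level and its opening releases C1 at the acid level without a redox step. The forward reaction must ionise C6 at the acyloxy group only and place OCH3 under thermodynamic control.

**C6–O back to C6–C1.** The oxygen between C6 and C1 in 13 is removed, so that C1 is bonded to C6 in ketone 12. A Baeyer–Villiger oxidation does this in the forward sense with one oxygen atom. An oxidative cleavage of a C1=C2 unit would break the wrong bond. Precursor 12 has all six carbons C1–C6 in a carbocycle. The forward step must migrate the oxygen-bearing quaternary C6 and not the methylene C2, and must leave the peroxide alone.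

**C6–O6 and C3–O3 (key cut).** Both C–O bonds of the peroxide in 12 are cut, leaving O2 and the achiral silyl dienol ether 9. The forward reaction passes through peroxide 10 and bicyclic silyl enol ether 11. Cutting only one C–O bond would require a separately made chiral hydroperoxide. A singlet-oxygen cycloaddition forms the same two bonds but gives the racemate. The stepwise anionic path makes C6–O6 first, inside a chiral ion pair, and so can be enantioselective. The cut removes the ring, the peroxide and both stereocentres at once. It asks for face selectivity at C6, ring closure faster than loss of the peroxide anion, and catalyst turnover.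

**O–Si and C6–C7.** 9 is the kinetic silyl dienol ether of enone 7 (through lithium dienolate 8). 7 is cut at C6–C7 into cyclohex-2-en-1-one 5 (as dienolate 6) and iodide 4. This is the only C–C bond made on the main line before the final coupling. The stereocentre of 7 is racemic and irrelevant, because it is flattened in 9.

**Electrophile.** Iodide 4 comes from chloride 3 by halide exchange, and 3 from 5-chloropent-1-yne 1 by C-silylation of acetylide 2.

## Roads not taken

Alternative 1: The cut is the C6–O6 bond alone. Hydroperoxy dimethyl ketal A1, with the full side chain and C1 as a silyl ether, would be treated with pyridinium p-toluenesulfonate in methanol. The ketal ionises, the C3 hydroperoxide adds to the oxocarbenium ion, and the reversible closure settles as the cis dioxane A2.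
- Merits: every event is precedented, the enyne is tolerated, and C6 is set by the same anomeric equilibrium that the chosen plan uses in step 7.
- Weak points: all the stereochemistry rests on A1. An enantioenriched secondary hydroperoxide has to be made by displacing a C3 sulfonate of a separately prepared chiral alcohol with a peroxide nucleophile, with elimination and erosion of configuration as known side paths. C1 arrives as a silyl ether, so desilylation and two oxidations must follow beside the peroxide and the enyne.
- Comparison: the ring closure here is more reliable than step 5 of the chosen plan, and that is a real advantage. Against it, the chosen plan creates C3 catalytically from an achiral diene and O2, needs no preformed chiral hydroperoxide, and delivers C1 directly as the acid.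

Alternative 2: The cut is a C4=C5 double bond introduced for the purpose. The acyclic peroxyketal A3 (a mixture at C6) carries a vinyl group on C6 and an enoate on C3. The second-generation Hoveyda–Grubbs catalyst, RuCl2(H2IMes)(=CH-C6H4-2-OiPr), would join C4 and C5 with loss of the enoate terminus as an acrylate, giving dihydrodioxine A4.
- Merits: ruthenium carbenes tolerate dialkyl peroxides, the closure is neutral, and C1 is already an ester.
- Weak points: A3 again needs a chiral allylic hydroperoxide at C3, and in addition an intermolecular mixed peroxyketal formation. The metathesis must engage a vinyl group on a fully substituted carbon and an electron-poor enoate, both reluctant partners. Afterwards C4=C5 must be saturated without touching the O–O bond or the alkyne. The allylic peroxyketal of A4 ionises easily. Five steps follow the key step (reduction, equilibration at C6, desilylation, coupling, ester hydrolysis).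
- Comparison: on tolerance of the peroxide in the ring-forming step this road is on firmer ground than the chosen plan. The chosen plan sets against it a shorter sequence after the key step and stereocontrol at C3 that is not outsourced to an earlier intermediate.

Alternative 3: The cut is the C3–C4 bond. Bromide A5, a β-peroxyacrylimide, would give a C4 radical with (Me3Si)3SiH and Et3B. The radical adds 6-exo-trig to C3 of the acrylimide held by MgI2 and chiral 2,2'-isopropylidenebis(4-phenyl-2-oxazoline) of the sense that sets 3S, giving imide A6.
- Merits: like the chosen plan it sets C3 by a catalyst, and it does so with a chiral Lewis acid and radical combination that is established for conjugate additions to oxazolidinone imides.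
- Weak points: the adduct radical at C2 sits β to O3, and β-peroxyalkyl radicals can collapse to epoxides with loss of an alkoxyl radical in competition with hydrogen transfer. The C4 radical can attack the O–O bond directly. Closure 6-exo is slower than the 5-exo cases on which the precedent rests. A5 needs an α-methoxy hydroperoxide added to a propiolimide. C6 is uncontrolled until a later equilibration, and the imide must be cleaved.
- Comparison: in catalyst precedent for the bond-forming event this road is arguably ahead. Its intermediates, however, place a carbon radical next to a peroxide. In the chosen plan the peroxide is formed in the last bond-forming event of the key step and meets no radical or reductant until the final coupling.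

Key step: step 5

Assumption: one of the pseudoenantiomeric N-benzylcinchonidinium and N-benzylcinchoninium fluorides is taken to expose the face of C6 that leads to (1S,4R)-12; the salt that does so is chosen by trial.

## Route

Step 1
Reactants: 1 5-chloropent-1-yne
Product: 3 (5-chloropent-1-yn-1-yl)triisopropylsilane, via (5-chloropent-1-yn-1-yl)lithium 2 (not isolated)
Conditions: nBuLi, THF, −78 °C; iPr3SiCl, −78 °C to rt
Reagents that add atoms: chlorotriisopropylsilane, CC(C)[Si](Cl)(C(C)C)C(C)C
Why: Deprotonation of the terminal alkyne by nBuLi at −78 °C is much faster than attack on the primary chloride, and C-silylation of a lithium acetylide is standard alkyne protection. The bulky silyl cap should survive amide bases, catalytic fluoride at low temperature, O2, peracid and acidic methanol.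

Step 2
Reactants: 3 (5-chloropent-1-yn-1-yl)triisopropylsilane
Product: 4 (5-iodopent-1-yn-1-yl)triisopropylsilane
Conditions: NaI, acetone, reflux
Reagents that add atoms: sodium iodide, [Na+].[I-]
Why: Finkelstein halide exchange, driven by precipitation of NaCl from acetone. The iodide is needed for the enolate alkylation.

Step 3
Reactants: 5 cyclohex-2-en-1-one; 4 (5-iodopent-1-yn-1-yl)triisopropylsilane
Product: 7 6-[5-(triisopropylsilyl)pent-4-yn-1-yl]cyclohex-2-en-1-one (racemic), via lithium cyclohexa-1,5-dien-1-olate 6 (not isolated)
Conditions: LiN(iPr)2, THF, −78 °C; 4, DMPU, −78 to −10 °C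
Reagents that add atoms: none
Why: Kinetic deprotonation of the enone by LiN(iPr)2 occurs at the α′ carbon and gives the cross-conjugated dienolate 6, which is C-alkylated by the primary iodide in an SN2 reaction accelerated by DMPU. The new stereocentre is racemic and is erased in step 4.

Step 4
Reactants: 7 6-[5-(triisopropylsilyl)pent-4-yn-1-yl]cyclohex-2-en-1-one
Product: 9 trimethyl({6-[5-(triisopropylsilyl)pent-4-yn-1-yl]cyclohexa-1,5-dien-1-yl}oxy)silane, via lithium dienolate 8 (not isolated)
Conditions: LiN(iPr)2, THF, −78 °C; Me3SiCl, −78 to 0 °C; pentane, filtration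
Reagents that add atoms: chlorotrimethylsilane, C[Si](C)(C)Cl
Why: A second kinetic α′-deprotonation (the γ-protons at C4 are removed more slowly by LiN(iPr)2 at −78 °C) and O-silylation give the 2-silyloxy-1,3-diene, the usual silyl dienol ether formation from an enone. The achiral product is used without chromatography because it hydrolyses easily.

Step 5
Reactants: 9 trimethyl({6-[5-(triisopropylsilyl)pent-4-yn-1-yl]cyclohexa-1,5-dien-1-yl}oxy)silane
Product: 12 (1S,4R)-4-[5-(triisopropylsilyl)pent-4-yn-1-yl]-2,3-dioxabicyclo[2.2.2]octan-5-one, via (6R)-6-hydroperoxy enone 10 (not isolated), via bicyclic trimethylsilyl enol ether 11 (not isolated)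
Conditions: N-benzylcinchonidinium or N-benzylcinchoninium fluoride (10 mol%, the pseudoenantiomer that gives (1S,4R)-12), O2 (1 atm), THF–toluene, 4 Å MS, −40 °C, dark; then aq citric acid, THF, 0 °C
Reagents that add atoms: dioxygen, O=O
Why: Proposed new method: fluoride from the catalyst removes Me3Si from 9 and leaves a cross-conjugated dienolate, ion-paired with the cinchona-derived ammonium cation, that is nucleophilic at carbon only at C6; single-electron transfer to triplet O2 and recombination at C6 give the peroxide anion of 10. This anion adds across the ring to the enone carbon C3 through a boat-shaped cyclohexenone, a 6-exo-trig closure of the one new ring (C3–C4–C5–C6–O6–O3), and the resulting bicyclic enolate takes Me3Si from a further molecule of 9 (or from Me3SiF) to give 11 and pass the chain on. Mild acid on work-up hydrolyses 11 to ketone 12. The closest known reaction types are the aerobic α-hydroperoxidation of α-substituted cyclic ketones under chiral quaternary ammonium phase-transfer salts, the generation of chiral ammonium enolates from silyl enol ethers with cinchona-derived ammonium fluorides, and the conjugate addition of hydroperoxides to enones; their union on a dienolate with transannular ring closure has not been shown. The quaternary carbon C6 is set by the chiral ion pair, which has to shield one enantiotopic face of the flat dienolate from O2; C3 is set by the tether alone, because the peroxide can reach C3 only on the face from which it hangs, so 4R at the quaternary bridgehead forces 1S. The step therefore needs enantiofacial selectivity only: regioselectivity follows from cross-conjugation (no negative charge at C2 or C4), and the triisopropylsilyl alkyne is inert to catalytic fluoride and O2 at −40 °C. Base is excluded after ring closure because 12 is a β-peroxy ketone that can reopen by retro-conjugate elimination.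

Step 6
Reactants: 12 (1S,4R)-4-[5-(triisopropylsilyl)pent-4-yn-1-yl]-2,3-dioxabicyclo[2.2.2]octan-5-one
Product: 13 (1R,5S)-1-[5-(triisopropylsilyl)pent-4-yn-1-yl]-2,6,7-trioxabicyclo[3.2.2]nonan-3-one
Conditions: mCPBA, CH2Cl2, 0 °C to rt
Reagents that add atoms: 3-chloroperoxybenzoic acid, OOC(=O)c1cccc(Cl)c1
Why: Baeyer–Villiger oxidation: in the peracid adduct the quaternary, oxygen-bearing bridgehead C6 should migrate in preference to the methylene C2, as α-oxygenated bridgeheads do in oxabicyclic ketones, and migration retains configuration at C6. The saturated peroxide bridge and the silylalkyne offer nothing for a peracid to attack.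

Step 7
Reactants: 13 (1R,5S)-1-[5-(triisopropylsilyl)pent-4-yn-1-yl]-2,6,7-trioxabicyclo[3.2.2]nonan-3-one
Product: 14 2-[(3S,6R)-6-methoxy-6-[5-(triisopropylsilyl)pent-4-yn-1-yl]-1,2-dioxan-3-yl]acetic acid
Conditions: pyridinium p-toluenesulfonate (cat.), MeOH, 0 °C to rt
Reagents that add atoms: methanol, CO
Why: Acid-catalysed solvolysis of an acyloxy peroxyketal: the carboxyl group leaves C6, a peroxycarbenium ion forms, and methanol captures it, so C1 is released as the free acid. Exchange at C6 is reversible, and the product should settle as the chair with OCH3 axial (anomeric effect) and both carbon substituents equatorial, which is 6R given 3S. The pyridinium acid is too weak to esterify the carboxylic acid at a useful rate at this temperature.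

Step 8
Reactants: 14 2-[(3S,6R)-6-methoxy-6-[5-(triisopropylsilyl)pent-4-yn-1-yl]-1,2-dioxan-3-yl]acetic acid
Product: 15 2-[(3S,6R)-6-methoxy-6-(pent-4-yn-1-yl)-1,2-dioxan-3-yl]acetic acid
Conditions: Bu4NF (3 equiv), THF, 0 °C; aq NaH2PO4
Reagents that add atoms: none
Why: Fluoride-induced protodesilylation of a silylalkyne. The acid is present as its carboxylate, whose α-protons are not acidic enough for retro-conjugate opening of the dioxane, and saturated 1,2-dioxanes tolerate Bu4NF at 0 °C.

Step 9
Reactants: 16 undec-1-yne
Product: 18 (1E)-1-iodoundec-1-ene, via (E)-undec-1-enylzirconocene chloride 17 (not isolated)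
Conditions: Cp2Zr(H)Cl, THF, rt; I2, 0 °C
Reagents that add atoms: iodine, II
Why: Hydrozirconation adds Zr–H syn across the terminal alkyne with zirconium at the terminal carbon, and iodinolysis of the C–Zr bond proceeds with retention, so the E iodoalkene results.

Step 10
Reactants: 15 2-[(3S,6R)-6-methoxy-6-(pent-4-yn-1-yl)-1,2-dioxan-3-yl]acetic acid; 18 (1E)-1-iodoundec-1-ene
Product: 19 2-[(3S,6R)-6-[(6E)-hexadec-6-en-4-yn-1-yl]-6-methoxy-1,2-dioxan-3-yl]acetic acid
Conditions: Pd(PPh3)4 (5 mol%), CuI (10 mol%), Et3N, THF, rt, degassed
Reagents that add atoms: none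
Why: Sonogashira coupling of a terminal alkyne with an E alkenyl iodide runs at room temperature with retention of alkene geometry. Oxidative addition of zerovalent palladium to the C–I bond is far faster than any reaction with a saturated dialkyl peroxide, and such couplings are known beside 1,2-dioxanes. The acid is present as its triethylammonium salt.

## Compound list

1 | 5-chloropent-1-yne | ClCCCC#C | starting material
2 | (5-chloropent-1-yn-1-yl)lithium | [Li]C#CCCCCl | intermediate (not isolated)
3 | (5-chloropent-1-yn-1-yl)triisopropylsilane | ClCCCC#C[Si](C(C)C)(C(C)C)C(C)C | intermediate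
4 | (5-iodopent-1-yn-1-yl)triisopropylsilane | ICCCC#C[Si](C(C)C)(C(C)C)C(C)C | intermediate
5 | cyclohex-2-en-1-one | O=C1C=CCCC1 | starting material
6 | lithium cyclohexa-1,5-dien-1-olate | [Li]OC1=CCCC=C1 | intermediate (not isolated)
7 | 6-[5-(triisopropylsilyl)pent-4-yn-1-yl]cyclohex-2-en-1-one (racemic) | O=C1C=CCCC1CCCC#C[Si](C(C)C)(C(C)C)C(C)C | intermediate
8 | lithium 6-[5-(triisopropylsilyl)pent-4-yn-1-yl]cyclohexa-1,5-dien-1-olate | [Li]OC1=C(CCCC#C[Si](C(C)C)(C(C)C)C(C)C)CCC=C1 | intermediate (not isolated)
9 | trimethyl({6-[5-(triisopropylsilyl)pent-4-yn-1-yl]cyclohexa-1,5-dien-1-yl}oxy)silane (achiral) | C[Si](C)(C)OC1=C(CCCC#C[Si](C(C)C)(C(C)C)C(C)C)CCC=C1 | intermediate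
10 | (6R)-6-hydroperoxy-6-[5-(triisopropylsilyl)pent-4-yn-1-yl]cyclohex-2-en-1-one, formed as its cinchona-derived ammonium peroxide | CC(C)[Si](C(C)C)(C(C)C)C#CCCC[C@@]1(OO)CCC=CC1=O | intermediate (not isolated)
11 | trimethyl({(1S,4R)-4-[5-(triisopropylsilyl)pent-4-yn-1-yl]-2,3-dioxabicyclo[2.2.2]oct-5-en-5-yl}oxy)silane | CC(C)[Si](C(C)C)(C(C)C)C#CCCC[C@]1(C(O[Si](C)(C)C)=C2)CC[C@@H]2OO1 | intermediate (not isolated)
12 | (1S,4R)-4-[5-(triisopropylsilyl)pent-4-yn-1-yl]-2,3-dioxabicyclo[2.2.2]octan-5-one | CC(C)[Si](C(C)C)(C(C)C)C#CCCC[C@]1(C(=O)C2)CC[C@@H]2OO1 | intermediate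
13 | (1R,5S)-1-[5-(triisopropylsilyl)pent-4-yn-1-yl]-2,6,7-trioxabicyclo[3.2.2]nonan-3-one | CC(C)[Si](C(C)C)(C(C)C)C#CCCC[C@]1(OC(=O)C2)CC[C@@H]2OO1 | intermediate
14 | 2-[(3S,6R)-6-methoxy-6-[5-(triisopropylsilyl)pent-4-yn-1-yl]-1,2-dioxan-3-yl]acetic acid | CC(C)[Si](C(C)C)(C(C)C)C#CCCC[C@]1(OC)CC[C@@H](CC(=O)O)OO1 | intermediate
15 | 2-[(3S,6R)-6-methoxy-6-(pent-4-yn-1-yl)-1,2-dioxan-3-yl]acetic acid | C#CCCC[C@]1(OC)CC[C@@H](CC(=O)O)OO1 | intermediate
16 | undec-1-yne | CCCCCCCCCC#C | starting material
17 | chloridobis(cyclopentadienyl)[(1E)-undec-1-en-1-yl]zirconium | CCCCCCCCC/C=C/[Zr](Cl)(C1C=CC=C1)C1C=CC=C1 | intermediate (not isolated)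
18 | (1E)-1-iodoundec-1-ene | CCCCCCCCC/C=C/I | intermediate
19 | 2-[(3S,6R)-6-[(6E)-hexadec-6-en-4-yn-1-yl]-6-methoxy-1,2-dioxan-3-yl]acetic acid | CCCCCCCCC/C=C/C#CCCC[C@]1(OC)CC[C@@H](CC(=O)O)OO1 | target

## Step count and risks

Total step count: 10. Longest linear sequence: 9 steps (steps 1 to 8 and step 10, from 1); step 9 is a one-step side branch.

Least certain steps:

1. Step 5 (key step, proposed new method).
 - What may go wrong: face discrimination in the oxygenation of a small, flexible dienolate may be poor. The peroxide anion may be reduced by a second dienolate (hydroxylation in place of peroxidation) or O-silylated before it closes. The transannular addition may reverse.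
 - Fallback (known chemistry): starting from 9, a dye-sensitised singlet-oxygen [4+2] cycloaddition (O2, light, 5,10,15,20-tetraphenylporphyrin, CH2Cl2, −78 °C) forms the same two C–O bonds without a catalyst and gives the racemic bicyclic silyl enol ether F1. Mild acid hydrolysis gives the racemic ketone F2. Preparative chromatography on a chiral stationary phase separates the wanted enantiomer from the (1R,4S) ketone F3. The route is rejoined at 12.

2. Step 3.
 - What may go wrong: slow SN2 attack of the enone enolate on an unactivated primary iodide allows proton exchange with the product, polyalkylation and self-condensation of the enone.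
 - Fallback: starting from 4, commercial cyclohexanone N,N-dimethylhydrazone is deprotonated with LiN(iPr)2 and alkylated to the hydrazone F4. Aqueous oxalic acid hydrolyses it to the 2-substituted cyclohexanone F5. LiN(iPr)2 and Me3SiCl give the kinetic silyl enol ether F6 on the unsubstituted side. Saegusa–Ito dehydrogenation with Pd(OAc)2 in MeCN returns to 7.

3. Step 6.
 - What may go wrong: the inductively withdrawing peroxide oxygen may slow migration of C6, so that C2 migrates or the reaction stalls. The acid by-product may open the acyloxy peroxyketal.
 - Fallback: starting from 12, NH2OH·HCl and NaOAc give the oxime F7. Methanesulfonyl chloride and Et3N give the oxime mesylate F8. In methanol this undergoes Beckmann fragmentation of the C6–C1 bond, and methanol traps the peroxycarbenium ion to give the methoxy ketal nitrile F9. iBu2AlH at −78 °C and hydrolysis give the aldehyde F10. Pinnick oxidation (NaClO2, NaH2PO4, 2-methylbut-2-ene) returns to 14.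

4. Step 7.
 - What may go wrong: methanol may attack the lactone carbonyl, or the liberated acid may esterify, giving a mixture of acid and methyl ester. Equilibration at C6 may be incomplete.
 - Fallback: starting from 13, the methanolysis is driven to the ester (TsOH, HC(OMe)3, MeOH), giving the methyl ester F11 after full equilibration. LiOH in THF–water at 0 °C returns to 14.

5. Step 10.
 - What may go wrong: if the carboxylate ties up copper and the coupling is sluggish, reduction of the O–O bond by phosphine or low-valent metal, and oxidative homocoupling of the alkyne, can take over.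
 - Fallback: starting from 15, Me3SiCHN2 in MeOH–toluene gives the methyl ester F12, which belongs to the ester class on which this coupling beside a 1,2-dioxane is established. Coupling with 18 gives the methyl ester F13, and LiOH in THF–water returns to 19.

## Further compounds

F1 | step 5 | racemic trimethyl({4-[5-(triisopropylsilyl)pent-4-yn-1-yl]-2,3-dioxabicyclo[2.2.2]oct-5-en-5-yl}oxy)silane | CC(C)[Si](C(C)C)(C(C)C)C#CCCCC1(C(O[Si](C)(C)C)=C2)CCC2OO1
F2 | step 5 | racemic 4-[5-(triisopropylsilyl)pent-4-yn-1-yl]-2,3-dioxabicyclo[2.2.2]octan-5-one | CC(C)[Si](C(C)C)(C(C)C)C#CCCCC1(C(=O)C2)CCC2OO1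
F3 | step 5 | (1R,4S)-4-[5-(triisopropylsilyl)pent-4-yn-1-yl]-2,3-dioxabicyclo[2.2.2]octan-5-one | CC(C)[Si](C(C)C)(C(C)C)C#CCCC[C@@]1(C(=O)C2)CC[C@H]2OO1
F4 | step 3 | 1,1-dimethyl-2-{2-[5-(triisopropylsilyl)pent-4-yn-1-yl]cyclohexylidene}hydrazine (racemic) | CN(C)N=C1CCCCC1CCCC#C[Si](C(C)C)(C(C)C)C(C)C
F5 | step 3 | 2-[5-(triisopropylsilyl)pent-4-yn-1-yl]cyclohexan-1-one (racemic) | O=C1CCCCC1CCCC#C[Si](C(C)C)(C(C)C)C(C)C
F6 | step 3 | trimethyl({6-[5-(triisopropylsilyl)pent-4-yn-1-yl]cyclohex-1-en-1-yl}oxy)silane (racemic) | C[Si](C)(C)OC1=CCCCC1CCCC#C[Si](C(C)C)(C(C)C)C(C)C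
F7 | step 6 | (1S,4R)-4-[5-(triisopropylsilyl)pent-4-yn-1-yl]-2,3-dioxabicyclo[2.2.2]octan-5-one oxime | CC(C)[Si](C(C)C)(C(C)C)C#CCCC[C@]1(C(=NO)C2)CC[C@@H]2OO1
F8 | step 6 | (1S,4R)-4-[5-(triisopropylsilyl)pent-4-yn-1-yl]-2,3-dioxabicyclo[2.2.2]octan-5-one O-methanesulfonyloxime | CC(C)[Si](C(C)C)(C(C)C)C#CCCC[C@]1(C(=NOS(C)(=O)=O)C2)CC[C@@H]2OO1
F9 | step 6 | 2-[(3S,6R)-6-methoxy-6-[5-(triisopropylsilyl)pent-4-yn-1-yl]-1,2-dioxan-3-yl]acetonitrile | CC(C)[Si](C(C)C)(C(C)C)C#CCCC[C@]1(OC)CC[C@@H](CC#N)OO1
F10 | step 6 | 2-[(3S,6R)-6-methoxy-6-[5-(triisopropylsilyl)pent-4-yn-1-yl]-1,2-dioxan-3-yl]acetaldehyde | CC(C)[Si](C(C)C)(C(C)C)C#CCCC[C@]1(OC)CC[C@@H](CC=O)OO1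
F11 | step 7 | methyl 2-[(3S,6R)-6-methoxy-6-[5-(triisopropylsilyl)pent-4-yn-1-yl]-1,2-dioxan-3-yl]acetate | CC(C)[Si](C(C)C)(C(C)C)C#CCCC[C@]1(OC)CC[C@@H](CC(=O)OC)OO1
F12 | step 10 | methyl 2-[(3S,6R)-6-methoxy-6-(pent-4-yn-1-yl)-1,2-dioxan-3-yl]acetate | C#CCCC[C@]1(OC)CC[C@@H](CC(=O)OC)OO1
F13 | step 10 | methyl 2-[(3S,6R)-6-[(6E)-hexadec-6-en-4-yn-1-yl]-6-methoxy-1,2-dioxan-3-yl]acetate | CCCCCCCCC/C=C/C#CCCC[C@]1(OC)CC[C@@H](CC(=O)OC)OO1
A1 | alternative 1 | tert-butyl{[(3S,12E)-3-hydroperoxy-6,6-dimethoxydocos-12-en-10-yn-1-yl]oxy}diphenylsilane | CCCCCCCCC/C=C/C#CCCCC(OC)(OC)CC[C@@H](CCO[Si](c1ccccc1)(c1ccccc1)C(C)(C)C)OO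
A2 | alternative 1 | tert-butyl({2-[(3S,6R)-6-[(6E)-hexadec-6-en-4-yn-1-yl]-6-methoxy-1,2-dioxan-3-yl]ethoxy})diphenylsilane | CCCCCCCCC/C=C/C#CCCC[C@]1(OC)CC[C@@H](CCO[Si](c2ccccc2)(c2ccccc2)C(C)(C)C)OO1
A3 | alternative 2 | dimethyl (2E,4R)-4-{[3-methoxy-8-(triisopropylsilyl)oct-1-en-7-yn-3-yl]peroxy}hex-2-enedioate (mixture at the peroxyketal carbon) | CC(C)[Si](C(C)C)(C(C)C)C#CCCCC(OC)(C=C)OO[C@H](CC(=O)OC)/C=C/C(=O)OC
A4 | alternative 2 | methyl 2-[(3R,6R)-6-methoxy-6-[5-(triisopropylsilyl)pent-4-yn-1-yl]-3,6-dihydro-1,2-dioxin-3-yl]acetate | CC(C)[Si](C(C)C)(C(C)C)C#CCCC[C@]1(OC)C=C[C@@H](CC(=O)OC)OO1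
A5 | alternative 3 | 3-[(2E)-3-{[1-bromo-3-methoxy-8-(triisopropylsilyl)oct-7-yn-3-yl]peroxy}prop-2-enoyl]-1,3-oxazolidin-2-one (racemic) | CC(C)[Si](C(C)C)(C(C)C)C#CCCCC(OC)(CCBr)OO/C=C/C(=O)N1CCOC1=O
A6 | alternative 3 | 3-{[(3S,6R)-6-methoxy-6-[5-(triisopropylsilyl)pent-4-yn-1-yl]-1,2-dioxan-3-yl]acetyl}-1,3-oxazolidin-2-one | CC(C)[Si](C(C)C)(C(C)C)C#CCCC[C@]1(OC)CC[C@@H](CC(=O)N2CCOC2=O)OO1
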